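**Retrosynthetic overview**

1. Numbering follows the target SMILES: C1 CHOAc, C2 CH2, C3 C(OH)iPr, C4 ring-fusion CH, C5 CH–O–aroyl, C6=C7(Me), C8 C=O, C9 CH2, C10 C–Me. α is the face of the C10 methyl, β the other; the target is (1S,3R,4R,5R,10S).
2. Feature: the C1–C2–C3 1,3-dioxygenated segment of the cyclopentane is an aldol/alkynylation motif. It is read as a three-atom tether between a C4≡C5 alkyne and a five-carbon C10=C9–C8(–C7–C6) 1-siloxy vinylcyclopropane whose oxygen becomes the C8 ketone.
3. Late disconnections: silyl ethers on the phenol and C3–OH; C6=C7 by Saegusa–Ito oxidation; C5–O aroyl ester; C4–H/C5–O by hydroboration of C4=C5; C7–Me by kinetic enolate methylation.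
4. Key disconnection: C4–C10 and C5–C6 by a rhodium-catalysed alkyne–vinylcyclopropane (5+2) cycloaddition, which closes the five-membered ring (C1–C2–C3–C4–C10) and the seven-membered ring (C4 to C10) in one operation from an acyclic enyne.
5. Precursor: C8 cyclopropane by Kulinkovich reaction of an enoate; C3–C4 by chelation-controlled ethynylation; C1–C2 by asymmetric boron aldol of 3-methylbutan-2-one with ethyl (E)-3-methyl-4-oxobut-2-enoate.

Key step: step 7

Remark (assumption): methyl-ketone enol borinates carrying the ligands of (+)-Ipc2BCl are taken to attack the Si face of aldehydes; were the sense opposite, (−)-Ipc2BCl would be used in step 1 with no other change.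

**Route**

Step 1
Reactants: 1 3-methylbutan-2-one; 2 ethyl (2E)-3-methyl-4-oxobut-2-enoate
Product: 5 ethyl (2E,4S)-4-hydroxy-3,7-dimethyl-6-oxooct-2-enoate, via enol borinate 3 (not isolated), via boron aldolate 4 (not isolated)
Conditions: (+)-Ipc2BCl, Et3N, Et2O, −78 → 0 °C; 2, −78 → −20 °C; then 30% H2O2, MeOH, pH 7 buffer, 0 °C
Reagents that add atoms: none
Why: Diisopinocampheylboron aldol reaction in which Ipc2BCl/Et3N enolises 1 on the methyl side and the enol borinate adds 1,2 to the aldehyde of 2 through a closed six-membered transition state, the chiral ligands directing attack to the Si face so that C1 is set as S, while the β,β-disubstituted enoate is untouched.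

Step 2
Reactants: 5 ethyl (2E,4S)-4-hydroxy-3,7-dimethyl-6-oxooct-2-enoate; 6 ethynylmagnesium bromide
Product: 8 ethyl (2E,4S,6R)-6-ethynyl-4,6-dihydroxy-3,7-dimethyloct-2-enoate, via magnesium alkoxide chelate 7 (not isolated)
Conditions: 6 (3.5 equiv), THF/CH2Cl2, −78 → −20 °C; aq. NH4Cl
Reagents that add atoms: none
Why: Chelation-controlled 1,2-addition (cyclic chelate model, 1,3-induction) in which the first equivalent forms the magnesium alkoxide, this binds the ketone in a six-membered half-chair with the alkenyl group equatorial, and a second acetylide attacks C3 axially so that the new C3–O is anti to C1–O along the alkyne-bearing chain (6R), the ester being inert to the alkynyl Grignard reagent at this temperature.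

Step 3
Reactants: 8 ethyl (2E,4S,6R)-6-ethynyl-4,6-dihydroxy-3,7-dimethyloct-2-enoate
Product: 9 ethyl (2E,4S,6R)-4-(tert-butyldimethylsilyloxy)-6-ethynyl-6-hydroxy-3,7-dimethyloct-2-enoate
Conditions: TBSCl, imidazole, DMF, 0 °C → rt
Reagents that add atoms: tert-butyldimethylsilyl chloride, CC(C)(C)[Si](C)(C)Cl
Why: Silylation with the silyl chloride and imidazole discriminates the secondary allylic C1–OH from the hindered tertiary propargylic C3–OH on steric grounds.

Step 4
Reactants: 9 ethyl (2E,4S,6R)-4-(tert-butyldimethylsilyloxy)-6-ethynyl-6-hydroxy-3,7-dimethyloct-2-enoate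
Product: 10 ethyl (2E,4S,6R)-4-(tert-butyldimethylsilyloxy)-6-ethynyl-3,7-dimethyl-6-(triethylsilyloxy)oct-2-enoate
Conditions: TESOTf, 2,6-lutidine, CH2Cl2, −78 → 0 °C
Reagents that add atoms: triethylsilyl trifluoromethanesulfonate, CC[Si](CC)(CC)OS(=O)(=O)C(F)(F)F
Why: Silyl triflate silylation reaches the hindered tertiary alcohol, which removes alkoxide-directed titanium chemistry at the alkyne in step 5 and installs the bulky C3–OSiEt3 group used for face control in step 7.

Step 5
Reactants: 10 ethyl (2E,4S,6R)-4-(tert-butyldimethylsilyloxy)-6-ethynyl-3,7-dimethyl-6-(triethylsilyloxy)oct-2-enoate; 11 ethylmagnesium bromide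
Product: 12 1-[(1E,3S,5R)-3-(tert-butyldimethylsilyloxy)-5-ethynyl-2,6-dimethyl-5-(triethylsilyloxy)hept-1-en-1-yl]cyclopropan-1-ol
Conditions: 11 (3.5 equiv, slow addition), Ti(OiPr)4 (0.3 equiv), THF, 0 °C → rt; aq. NH4Cl
Reagents that add atoms: none
Why: Kulinkovich reaction in which the titanacyclopropane formed from EtMgBr and Ti(OiPr)4 adds twice to the ester carbonyl as a 1,2-dicarbanion equivalent to give the cyclopropanol, β,β-disubstitution of the enoate disfavouring conjugate addition, while the terminal alkyne is only deprotonated by excess Grignard reagent and returns on work-up.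

Step 6
Reactants: 12 1-[(1E,3S,5R)-3-(tert-butyldimethylsilyloxy)-5-ethynyl-2,6-dimethyl-5-(triethylsilyloxy)hept-1-en-1-yl]cyclopropan-1-ol
Product: 13 tris-silylated enyne vinylcyclopropane (1E,3S,5R; cyclopropyl OTBS; C1–OTBS; C3–OTES in route numbering)
Conditions: TBSOTf, 2,6-lutidine, CH2Cl2, −78 °C
Reagents that add atoms: tert-butyldimethylsilyl trifluoromethanesulfonate, CC(C)(C)[Si](C)(C)OS(=O)(=O)C(F)(F)F
Why: Silyl triflate silylation of the tertiary cyclopropanol under buffered, cold conditions avoids the acid-induced ring expansion of 1-vinylcyclopropanols to cyclobutanones and completes the 1-siloxy vinylcyclopropane.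

Step 7
Reactants: 13 tris-silylated enyne vinylcyclopropane
Product: 14 (1S,3R,10S)-hydroazulene diene (1α-OTBS; 3β-OTES; 3α-iPr; 10α-Me; C4=C5; C8=C9 enol OTBS)
Conditions: [Rh(CO)2Cl]2 (5 mol%), ClCH2CH2Cl (0.02 M), 70 °C
Reagents that add atoms: none
Why: Monovalent rhodium binds the C10=C9 alkene, cleaves one of the two equivalent C8–CH2 bonds of the cyclopropane to a trivalent σ-alkyl/π-allyl rhodacycle, the tethered alkyne inserts at the allyl terminus (C4–C10) and C(sp2)–C(sp3) reductive elimination forms C5–C6 and releases monovalent rhodium. The closest known reaction type is the rhodium-catalysed intramolecular alkyne–vinylcyclopropane (5+2) cycloaddition, including its 1-siloxy vinylcyclopropane variant, in which the oxygen substituent speeds ring cleavage and leaves the C8=C9 enol silane as the masked C8 ketone. The five-membered ring (C1–C2–C3–C4–C10) closes by 5-exo-dig insertion of the alkyne across the three-atom tether, and the seven-membered ring (C4 to C10) closes by reductive elimination from the eight-membered rhodacycle. C10, the only new stereocentre, is set by the tether: with C1–H in the alkene plane syn to H9 (A(1,3) strain minimised) the forming cyclopentene adopts an envelope with C1–OTBS and the C3 isopropyl group pseudo-equatorial, and the pseudo-axial C3–OSiEt3 group blocks the face that would bring the C10 methyl syn to it, so the methyl should end cis to C1–O and trans to C3–O. The step needs this facial selectivity and enough reactivity at a terminus that becomes quaternary; the E alkene keeps the tether on the outer position of the allyl, the symmetric cyclopropane removes any regiochemical choice in C–C cleavage, and the donor siloxy group offsets the retarding methyl cis to the ring. Because the alkyne leaves C4 trigonal, no ring-fusion relationship is fixed here; it is set in step 13.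

Step 8
Reactants: 14 (1S,3R,10S)-hydroazulene diene
Product: 15 (1S,3R,10S)-hydroazulen-8-one (1α-OTBS; 3β-OTES; 4-ene)
Conditions: Bu4NF (1.05 equiv), AcOH (1.2 equiv), THF, −40 → 0 °C
Reagents that add atoms: none
Why: Fluoride-induced desilylation cleaves the Si–O bond of the enol ether far faster than those of the alkyl silyl ethers because an enolate is expelled, and acetic acid protonates it at C9 (no stereocentre) to unmask the C8 ketone without exposing the tertiary allylic C3 ether to strong acid.

Step 9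
Reactants: 15 (1S,3R,10S)-hydroazulen-8-one
Product: 17 7-methyl ketone (7RS; 1α-OTBS; 3β-OTES; 4-ene), via lithium enolate 16 (not isolated)
Conditions: LiN(iPr)2, THF, −78 °C; MeI, DMPU, −78 → −40 °C
Reagents that add atoms: iodomethane, CI
Why: Kinetic enolate alkylation in which the amide base removes a proton from the unhindered C7 methylene in preference to the neopentyl C9 methylene next to quaternary C10 and the enolate is C-methylated, the C7 configuration being immaterial because C7 becomes trigonal in step 17.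

Step 10
Reactants: 17 7-methyl ketone
Product: 18 8,8-ethylenedioxy ketal (7RS; 1α-OTBS; 3β-OTES; 4-ene)
Conditions: Me3SiOCH2CH2OSiMe3, Me3SiOTf (5 mol%), CH2Cl2, −78 → −20 °C; pyridine quench
Reagents that add atoms: 1,2-bis(trimethylsilyloxy)ethane, C[Si](C)(C)OCCO[Si](C)(C)C
Why: Silyl triflate-catalysed ketalisation with the bis-silylated glycol, driven by formation of hexamethyldisiloxane, masks the ketone against borane under cold aprotic conditions that the silyl ethers, including the hindered tertiary allylic one, should tolerate.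

Step 11
Reactants: 18 8,8-ethylenedioxy ketal
Product: 19 ketal 1α,3β-diol (7RS; 4-ene)
Conditions: Bu4NF, THF, rt → 45 °C
Reagents that add atoms: none
Why: Fluoride desilylation removes both alkyl silyl ethers while ketal and alkene are inert, exposing C1–OH for acylation and leaving a small C3–OH on the β face for step 13.

Step 12
Reactants: 19 ketal 1α,3β-diol
Product: 20 1α-acetate (3β-OH; 4-ene; ketal; 7RS)
Conditions: Ac2O, pyridine, DMAP (cat.), CH2Cl2, 0 °C → rt
Reagents that add atoms: acetic anhydride, CC(=O)OC(C)=O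
Why: Nucleophile-catalysed acetylation is selective for the secondary C1–OH because the tertiary C3–OH flanked by the isopropyl group is not acylated under these mild conditions.

Step 13
Reactants: 20 1α-acetate
Product: 22 (1S,3R,4R,5R,10S)-3β,5β-diol 1α-acetate (4β-H trans-fused; ketal; 7RS), via alkylborane 21 (not isolated)
Conditions: BH3·THF, THF, 0 °C → rt; then NaBO3·4H2O, THF/H2O, rt
Reagents that add atoms: sodium perborate tetrahydrate (NaBO3·4H2O), [Na+].[Na+].O[B-]1(O)OO[B-](O)(O)OO1
Why: Hydroboration–oxidation in which borane adds syn across C4=C5 with boron on the less substituted C5 and hydrogen on C4 from the β face, which carries only the C3 oxygen and the C9 methylene whereas the α face carries the C10 methyl and the C3 isopropyl group, and perborate oxidation with retention should give the 4β-H (trans ring fusion) and 5β-OH centres without cleaving the acetate.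

Step 14
Reactants: 23 4-hydroxybenzoic acid
Product: 25 4-(tert-butyldimethylsilyloxy)benzoic acid, via silyl ester 24 (not isolated)
Conditions: TBSCl (2.2 equiv), imidazole, DMF, rt; then AcOH/THF/H2O, rt
Reagents that add atoms: tert-butyldimethylsilyl chloride, CC(C)(C)[Si](C)(C)Cl
Why: Exhaustive silylation followed by hydrolysis of the labile silyl ester, which is cleaved much faster than the aryl silyl ether, gives the phenol-protected acid.

Step 15
Reactants: 22 3β,5β-diol 1α-acetate; 25 4-(tert-butyldimethylsilyloxy)benzoic acid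
Product: 26 5β-[4-(tert-butyldimethylsilyloxy)benzoate] (1α-OAc; 3β-OH; ketal; 7RS)
Conditions: EDC·HCl, DMAP, CH2Cl2, rt
Reagents that add atoms: none
Why: Steglich esterification acylates the secondary C5–OH, the tertiary C3–OH being unreactive toward the acylpyridinium intermediate.

Step 16
Reactants: 26 5β-aroate ketal
Product: 27 8-ketone (1α-OAc; 3β-OH; 5β-aroate; 7RS)
Conditions: PPTS, acetone/H2O, 50 °C
Reagents that add atoms: water, O
Why: Acid-catalysed acetal hydrolysis regenerates the C8 ketone, the C3 alcohol no longer being allylic after step 13 and the esters and aryl silyl ether tolerating pyridinium tosylate.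

Step 17
Reactants: 27 8-ketone
Product: 29 C6=C7 enone 3β-trimethylsilyl ether (1α-OAc; 5β-aroate with aryl OTBS), via bis(trimethylsilyl) enol ether 28 (not isolated)
Conditions: Me3SiOTf, Et3N, CH2Cl2, 0 °C → rt; then Pd(OAc)2, MeCN, rt
Reagents that add atoms: trimethylsilyl trifluoromethanesulfonate, C[Si](C)(C)OS(=O)(=O)C(F)(F)F
Why: Saegusa–Ito oxidation in which equilibrating silylation gives the more substituted C7=C8 enol ether (and caps C3–OH), divalent palladium forms the C7 palladium enolate and β-hydride elimination toward C6 gives the C6=C7 enone and zerovalent palladium, the C9 regioisomer being unable to eliminate because C10 is quaternary.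

Step 18
Reactants: 29 C6=C7 enone 3β-trimethylsilyl ether
Product: 30 target CNP0087181.1, (1S,3R,4R,5R,10S)-1α-acetoxy-3β-hydroxy-3α-isopropyl-7,10α-dimethyl-8-oxobicyclo[5.3.0]dec-6-en-5β-yl 4-hydroxybenzoate (route numbering)
Conditions: HF·pyridine, pyridine, THF, 0 °C → rt
Reagents that add atoms: none
Why: Fluoride desilylation cleaves the aryl tert-butyldimethylsilyl ether and the tertiary trimethylsilyl ether under buffered conditions that leave the acetate, the allylic aroate and the enone intact.

**Compound list**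

1 | 3-methylbutan-2-one | CC(C)C(C)=O | starting material
2 | ethyl (2E)-3-methyl-4-oxobut-2-enoate | CCOC(=O)/C=C(\C)C=O | starting material
3 | 3-methylbut-1-en-2-yl bis[(1S,2R,3S,5S)-isopinocampheyl]borinate (enol borinate of 1) | C=C(OB([C@H]1C[C@H]2C[C@@H]([C@@H]1C)C2(C)C)[C@H]1C[C@H]2C[C@@H]([C@@H]1C)C2(C)C)C(C)C | intermediate
4 | diisopinocampheylboron aldolate of 5 | CC(C)C(=O)C[C@H](OB([C@H]1C[C@H]2C[C@@H]([C@@H]1C)C2(C)C)[C@H]1C[C@H]2C[C@@H]([C@@H]1C)C2(C)C)/C(C)=C/C(=O)OCC | intermediate
5 | ethyl (2E,4S)-4-hydroxy-3,7-dimethyl-6-oxooct-2-enoate (chain C4 = route C1) | O[C@H](/C(C)=C/C(=O)OCC)CC(=O)C(C)C | intermediate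
6 | ethynylmagnesium bromide | C#C[Mg]Br | starting material
7 | bromomagnesium alkoxide (chelate) of 5 | Br[Mg]O[C@H](/C(C)=C/C(=O)OCC)CC(=O)C(C)C | intermediate
8 | ethyl (2E,4S,6R)-6-ethynyl-4,6-dihydroxy-3,7-dimethyloct-2-enoate (chain C6 = route C3) | O[C@H](/C(C)=C/C(=O)OCC)C[C@@](O)(C(C)C)C#C | intermediate
9 | ethyl (2E,4S,6R)-4-(tert-butyldimethylsilyloxy)-6-ethynyl-6-hydroxy-3,7-dimethyloct-2-enoate | CC(C)(C)[Si](C)(C)O[C@H](/C(C)=C/C(=O)OCC)C[C@@](O)(C(C)C)C#C | intermediate
10 | ethyl (2E,4S,6R)-4-(tert-butyldimethylsilyloxy)-6-ethynyl-3,7-dimethyl-6-(triethylsilyloxy)oct-2-enoate | CC(C)(C)[Si](C)(C)O[C@H](/C(C)=C/C(=O)OCC)C[C@@](O[Si](CC)(CC)CC)(C(C)C)C#C | intermediate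
11 | ethylmagnesium bromide | CC[Mg]Br | starting material
12 | 1-[(1E,3S,5R)-3-(tert-butyldimethylsilyloxy)-5-ethynyl-2,6-dimethyl-5-(triethylsilyloxy)hept-1-en-1-yl]cyclopropan-1-ol | CC(C)(C)[Si](C)(C)O[C@H](/C(C)=C/C1(O)CC1)C[C@@](O[Si](CC)(CC)CC)(C(C)C)C#C | intermediate
13 | tert-butyldimethylsilyl ether of 12 (tris-silylated enyne vinylcyclopropane; 1E,3S,5R) | CC(C)(C)[Si](C)(C)O[C@H](/C(C)=C/C1(O[Si](C)(C)C(C)(C)C)CC1)C[C@@](O[Si](CC)(CC)CC)(C(C)C)C#C | intermediate
14 | (1S,3R,10S)-1α,8-bis(tert-butyldimethylsilyloxy)-3α-isopropyl-10α-methyl-3β-(triethylsilyloxy)bicyclo[5.3.0]deca-4,8-diene (route numbering) | CC(C)(C)[Si](C)(C)O[C@H]1C[C@@](O[Si](CC)(CC)CC)(C(C)C)C2=CCCC(O[Si](C)(C)C(C)(C)C)=C[C@]12C | intermediate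
15 | (1S,3R,10S)-1α-(tert-butyldimethylsilyloxy)-3α-isopropyl-10α-methyl-3β-(triethylsilyloxy)bicyclo[5.3.0]dec-4-en-8-one | CC(C)(C)[Si](C)(C)O[C@H]1C[C@@](O[Si](CC)(CC)CC)(C(C)C)C2=CCCC(=O)C[C@]12C | intermediate
16 | C7=C8 lithium enolate of 15 | CC(C)(C)[Si](C)(C)O[C@H]1C[C@@](O[Si](CC)(CC)CC)(C(C)C)C2=CCC=C(O[Li])C[C@]12C | intermediate
17 | (1S,3R,10S,7RS)-1α-(tert-butyldimethylsilyloxy)-3α-isopropyl-7,10α-dimethyl-3β-(triethylsilyloxy)bicyclo[5.3.0]dec-4-en-8-one (C7 epimers) | CC(C)(C)[Si](C)(C)O[C@H]1C[C@@](O[Si](CC)(CC)CC)(C(C)C)C2=CCC(C)C(=O)C[C@]12C | intermediate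
18 | 8,8-ethylenedioxy ketal of 17 | CC(C)(C)[Si](C)(C)O[C@H]1C[C@@](O[Si](CC)(CC)CC)(C(C)C)C2=CCC(C)C3(OCCO3)C[C@]12C | intermediate
19 | (1S,3R,10S,7RS)-8,8-ethylenedioxy-3α-isopropyl-7,10α-dimethylbicyclo[5.3.0]dec-4-ene-1α,3β-diol | O[C@H]1C[C@@](O)(C(C)C)C2=CCC(C)C3(OCCO3)C[C@]12C | intermediate
20 | 1α-acetate of 19 | CC(=O)O[C@H]1C[C@@](O)(C(C)C)C2=CCC(C)C3(OCCO3)C[C@]12C | intermediate
21 | C5β alkylborane (C3 O-borane) from 20 | CC(=O)O[C@H]1C[C@@](OB)(C(C)C)[C@H]2[C@H](B)CC(C)C3(OCCO3)C[C@]12C | intermediate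
22 | (1S,3R,4R,5R,10S,7RS)-1α-acetoxy-8,8-ethylenedioxy-3α-isopropyl-7,10α-dimethylbicyclo[5.3.0]decane-3β,5β-diol (4β-H) | CC(=O)O[C@H]1C[C@@](O)(C(C)C)[C@H]2[C@H](O)CC(C)C3(OCCO3)C[C@]12C | intermediate
23 | 4-hydroxybenzoic acid | OC(=O)c1ccc(O)cc1 | starting material
24 | tert-butyldimethylsilyl 4-(tert-butyldimethylsilyloxy)benzoate | CC(C)(C)[Si](C)(C)OC(=O)c1ccc(O[Si](C)(C)C(C)(C)C)cc1 | intermediate
25 | 4-(tert-butyldimethylsilyloxy)benzoic acid | CC(C)(C)[Si](C)(C)Oc1ccc(cc1)C(=O)O | intermediate
26 | 5β-[4-(tert-butyldimethylsilyloxy)benzoate] of 22 | CC(=O)O[C@H]1C[C@@](O)(C(C)C)[C@H]2[C@H](OC(=O)c3ccc(O[Si](C)(C)C(C)(C)C)cc3)CC(C)C4(OCCO4)C[C@]12C | intermediate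
27 | 8-ketone from 26 (1α-OAc; 3β-OH; 5β-aroate; 7RS) | CC(=O)O[C@H]1C[C@@](O)(C(C)C)[C@H]2[C@H](OC(=O)c3ccc(O[Si](C)(C)C(C)(C)C)cc3)CC(C)C(=O)C[C@]12C | intermediate
28 | C7=C8 trimethylsilyl enol ether, 3β-trimethylsilyl ether of 27 | CC(=O)O[C@H]1C[C@@](O[Si](C)(C)C)(C(C)C)[C@H]2[C@H](OC(=O)c3ccc(O[Si](C)(C)C(C)(C)C)cc3)CC(C)=C(O[Si](C)(C)C)C[C@]12C | intermediate
29 | C6=C7 enone, 3β-trimethylsilyl ether, aryl tert-butyldimethylsilyl ether | CC(=O)O[C@H]1C[C@@](O[Si](C)(C)C)(C(C)C)[C@H]2[C@H](OC(=O)c3ccc(O[Si](C)(C)C(C)(C)C)cc3)C=C(C)C(=O)C[C@]12C | intermediate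
30 | CNP0087181.1, (1S,3R,4R,5R,10S)-1α-acetoxy-3β-hydroxy-3α-isopropyl-7,10α-dimethyl-8-oxobicyclo[5.3.0]dec-6-en-5β-yl 4-hydroxybenzoate (route numbering) | CC(=O)O[C@H]1C[C@@](O)(C(C)C)[C@H]2[C@H](OC(=O)c3ccc(O)cc3)C=C(C)C(=O)C[C@]12C | target

**Step count and risks**

Total step count: 18. Longest linear sequence: 17 steps (steps 1–13 and 15–18; step 14 prepares acid 25).

Steps most likely to fail:

1. Step 7 (key cycloaddition). The process at risk is face selection at C10, because the A(1,3) preference at C1 and the gauche contact of C1–OTBS with the C10 methyl pull in opposite directions. Alkyne insertion at an allyl terminus that becomes quaternary may also stall, letting the siloxy vinylcyclopropane isomerise instead. The fallback makes C1 trigonal during the cycloaddition and sets it afterwards; it sets out from diol 8 and returns at 14. TESOTf/2,6-lutidine silylates both hydroxyls to give the bis(triethylsilyl) ether F1. The Kulinkovich reaction of step 5 gives the cyclopropanol F2, and TBSOTf/2,6-lutidine gives the siloxycyclopropane F3. Pyridinium tosylate in methanol removes only the secondary allylic triethylsilyl group to give the allylic alcohol F4, which Dess–Martin periodinane oxidises to the C1 enone F5. Cycloaddition of F5 with [Rh(CO)2Cl]2 then has only the C3 centre to obey (isopropyl pseudo-equatorial, methyl anti to the siloxy group) and should give the bicyclic C1 ketone F6. NaBH4 in ethanol delivers hydride to C1 from the β face, anti to the angular methyl, to give the 1α-alcohol F7, and TBSOTf/2,6-lutidine converts it into 14.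

2. Step 13 (hydroboration). The process at risk is face selection: borane may approach from the α face and give the cis-fused 4α-H/5α-OH isomer, or add so slowly to the hindered alkene that the acetate is eroded. The fallback fixes the C5 oxygen by hydroxyl direction; it sets out from 20 and returns at 22. VO(acac)2 with tert-butyl hydroperoxide epoxidises C4=C5 syn to the free C3 hydroxyl to give the 4β,5β-epoxide F8. Cp2TiCl (trivalent titanium, from Cp2TiCl2 and Zn) with 1,4-cyclohexadiene opens the epoxide homolytically at the more substituted C4, keeping the C5–O bond and its β configuration. The tertiary C4 radical should take up hydrogen anti to the C10 methyl and the isopropyl group to give 22.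

3. Step 5 (Kulinkovich reaction). The process at risk is diversion of the low-valent titanium species by complexation with the alkyne, or conjugate addition of the Grignard reagent to the enoate. The fallback builds the siloxycyclopropane without titanium; it sets out from ester 10 and returns at 13. MeNHOMe·HCl/iPrMgCl gives the Weinreb amide F9, MeMgBr gives the methyl ketone F10, and TBSOTf/Et3N gives the 2-siloxy diene F11. Simmons–Smith cyclopropanation (Et2Zn, CH2I2) of the electron-rich enol ether double bond then gives 13.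

**Further compounds**

F1 | step 7 | ethyl (2E,4S,6R)-6-ethynyl-3,7-dimethyl-4,6-bis(triethylsilyloxy)oct-2-enoate | CC[Si](CC)(CC)O[C@H](/C(C)=C/C(=O)OCC)C[C@@](O[Si](CC)(CC)CC)(C(C)C)C#C
F2 | step 7 | 1-[(1E,3S,5R)-5-ethynyl-2,6-dimethyl-3,5-bis(triethylsilyloxy)hept-1-en-1-yl]cyclopropan-1-ol | CC[Si](CC)(CC)O[C@H](/C(C)=C/C1(O)CC1)C[C@@](O[Si](CC)(CC)CC)(C(C)C)C#C
F3 | step 7 | tert-butyldimethylsilyl ether of F2 (siloxycyclopropane) | CC[Si](CC)(CC)O[C@H](/C(C)=C/C1(O[Si](C)(C)C(C)(C)C)CC1)C[C@@](O[Si](CC)(CC)CC)(C(C)C)C#C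
F4 | step 7 | C1 allylic alcohol (cyclopropyl OTBS; C3–OTES) | O[C@H](/C(C)=C/C1(O[Si](C)(C)C(C)(C)C)CC1)C[C@@](O[Si](CC)(CC)CC)(C(C)C)C#C
F5 | step 7 | C1 enone (cyclopropyl OTBS; C3–OTES) | O=C(/C(C)=C/C1(O[Si](C)(C)C(C)(C)C)CC1)C[C@@](O[Si](CC)(CC)CC)(C(C)C)C#C
F6 | step 7 | bicyclic C1 ketone (3β-OTES; 10α-Me; C4=C5; C8=C9 enol OTBS) | O=C1C[C@@](O[Si](CC)(CC)CC)(C(C)C)C2=CCCC(O[Si](C)(C)C(C)(C)C)=C[C@]12C
F7 | step 7 | bicyclic 1α-alcohol (3β-OTES; 10α-Me; C4=C5; C8=C9 enol OTBS) | O[C@H]1C[C@@](O[Si](CC)(CC)CC)(C(C)C)C2=CCCC(O[Si](C)(C)C(C)(C)C)=C[C@]12C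
F8 | step 13 | 4β,5β-epoxide of 20 | CC(=O)O[C@H]1C[C@@](O)(C(C)C)[C@@]2(O3)[C@H]3CC(C)C4(OCCO4)C[C@]12C
F9 | step 5 | N-methoxy-N-methyl amide (Weinreb amide) from 10 | CC(C)(C)[Si](C)(C)O[C@H](/C(C)=C/C(=O)N(C)OC)C[C@@](O[Si](CC)(CC)CC)(C(C)C)C#C
F10 | step 5 | methyl ketone (3E,5S,7R)-5-(tert-butyldimethylsilyloxy)-7-ethynyl-4,8-dimethyl-7-(triethylsilyloxy)non-3-en-2-one | CC(C)(C)[Si](C)(C)O[C@H](/C(C)=C/C(C)=O)C[C@@](O[Si](CC)(CC)CC)(C(C)C)C#C
F11 | step 5 | 2-(tert-butyldimethylsilyloxy) diene from F10 | CC(C)(C)[Si](C)(C)O[C@H](/C(C)=C/C(=C)O[Si](C)(C)C(C)(C)C)C[C@@](O[Si](CC)(CC)CC)(C(C)C)C#C
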